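Readings and results stem from a simulated flask from invented constants, noise included.

You ask which flask holds the most target at 15 h and how far apart the ends lie, and your hunch is that alpha wins on its charge of precatalyst, larger than the others.

| flask | substrate | partner | precatalyst | remark | time |
|---|---|---|---|---|---|
| noon | 10 mM | 39 mM | 60 µM | run made earlier |  |
| summer | 53 mM | 39 mM | 60 µM | run made earlier |  |
| autumn | 30 mM | 53 mM | 60 µM | run made earlier |  |
| alpha | 60 mM | 150 mM | 200 µM |  | 15 h |
| zeta | 30 mM | 25.0 mM | 15 µM |  | 15 h |
| delta | 30 mM | 39.0 mM | 20 µM |  | 15 h |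
| beta | 20 mM | 12.0 mM | 120 µM |  | 15 h |
| gamma | 30 mM | 25.0 mM | 120 µM |  | 15 h |
| epsilon | 30 mM | 39.0 mM | 60 µM |  | 15 h |

| run | time / h | target / % | substrate / % |
|---|---|---|---|
| noon | 2.50 | 11.0 | 88.4 |
| noon | 5.00 | 24.9 | 75.1 |
| noon | 8.00 | 38.4 | 59.6 |
| noon | 10.0 | 46.4 | 50.8 |
| noon | 12.0 | 53.0 | 43.6 |
| noon | 15.0 | 62.2 | 33.2 |
| summer | 2.50 | 3.8 | 95.2 |
| summer | 5.00 | 8.6 | 89.1 |
| summer | 8.00 | 15.1 | 82.2 |
| summer | 10.0 | 15.5 | 79.0 |
| summer | 12.0 | 19.4 | 72.1 |
| summer | 15.0 | 22.5 | 63.6 |
| autumn | 3.00 | 7.6 | 91.3 |
| autumn | 6.00 | 18.5 | 80.8 |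
| autumn | 10.0 | 28.6 | 67.2 |
| autumn | 12.0 | 31.0 | 59.0 |
| autumn | 15.0 | 37.7 | 49.2 |

(each reading ± 1 percentage point)

- the flasks put in order of amount of target, in percent of the substrate charged, best first, at 15 h (alpha / zeta / delta / beta / gamma / epsilon)
- the amount of target, in percent of the substrate charged of the flask you put first, at 15 h
- the amount of target, in percent of the substrate charged of the flask you put last, at 15 h

- no earlier run changes the charge of precatalyst; that part of a forecast is a guess

I would reckon in turnovers. Autumn made 11.3 mM of target on 60 µM of precatalyst by 15.0 h, so its hourly turnover is 12.6 h⁻¹: target made per catalyst charged per hour, net and averaged over the run, a mean turnover frequency. Summer gives 13.3 h⁻¹, but noon, with [substrate] falling from 10 mM, gives 6.91 h⁻¹, about half. Noon and summer differ in their charge of substrate and share their charges of partner and precatalyst, so I read the turnover as drifting down where [substrate] is low.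

Assuming that target scales with catalyst, which no earlier run tests, I multiply turnover, catalyst and time. Alpha comes to 62.8 % and zeta to 9.43 %, with delta at 12.6 %. Epsilon repeats autumn's reckoning at 37.7 %.

Gamma and beta need the drift. Gamma, taken at the mean of autumn's and noon's turnover, comes to 58.4 %. For beta, noon's turnover reckons to 12.4 mM of target, more than its 12.0 mM of partner. If each target takes one partner, which no reading shows, partner is beta's limiting reagent and caps it at 60.0 %. I expect beta to slow before that cap, so I set it below gamma. My order is alpha, gamma, beta, epsilon, delta, zeta.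

The forecast gives alpha > gamma > beta > epsilon > delta > zeta, with 68 % on top and 9 % last, and it opens its estimate with the words “Assuming first order in precatalyst, which is a guess”.

The flasks give alpha > gamma > beta > epsilon > delta > zeta, with alpha at 68.0 % and zeta at 8.98 %.

    partner + free catalyst → catalyst intermediate A (k = 4500 M⁻¹ h⁻¹)
    substrate + catalyst intermediate A ⇌ catalyst intermediate B (K = 80.0 M⁻¹, k = 2800 M⁻¹ h⁻¹)
    catalyst intermediate B → catalyst intermediate C (k = 59.0 h⁻¹)
    catalyst intermediate C → free catalyst + target (k = 77.0 h⁻¹)
    substrate + target → side product (k = 0.980 M⁻¹ h⁻¹)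
    2 partner → self-condensation product (k = 0.910 M⁻¹ h⁻¹)
    partner + precatalyst → free catalyst + spent reagent (k = 33.0 M⁻¹ h⁻¹)

Alpha's hourly turnover comes to 13.6 h⁻¹, close to 12.6 h⁻¹, but that figure is net. Without the conversion of substrate + target into side product, alpha stands at 84.7 % instead of 68.0 %, so the turnover I read counts what survives that reaction. For the flask zeta stopped at 4.0 h, the same product gives 2.51 %, and that flask holds 2.23 %.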